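The saturated ring of the tetralin is opened between C1 and C2, and everything rests on that. The key step uses two features of that ring: the hydroxyl on C1, a benzylic carbon bound to C8a of ring A, can be brought in by way of boron, and the neighbouring C2 is an unhindered CH2 group that shifts readily from boron to carbon. One operation (benzylic lithiation next to a carbamate, capture by a boronate tethered through C2, ring-contracting 1,2-shift) forms C1–C2, closes the six-membered carbocycle and leaves boron on C1. The precursor is an open-chain (S)-1,1-diaryl-3-borylpropane whose ring A bears the carbamoyloxymethyl group; C4 is set earlier by asymmetric allylic arylation, and C1 is adjusted to cis afterwards.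

Key step: step 10

Remark on the chemistry (assumption): atom numbers are those of the tetralin of the target (C1 carbinol, C4 diarylmethine, C4a/C8a fusion atoms, ring A = its benzene ring); ArN = 5-methoxy-4-{[tri(propan-2-yl)silyl]oxy}naphthalen-1-yl, Cb = N,N-di(propan-2-yl)carbamoyl; the ring contraction is expected to place boron anti to the C4 naphthyl group, so its product is drawn as the 1,4-trans boronate and the cis relation of the target is installed afterwards through the C1 ketone, a sequence that reaches the target from either C1 epimer.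

Step 1
Reactants: 1 2-bromo-3-methoxybenzaldehyde
Product: 2 (2-bromo-3-methoxyphenyl)methanol
Conditions: NaBH4, MeOH, 0 °C
Reagents that add atoms: none
Why: Borohydride 1,2-reduction of the aldehyde is chemoselective and leaves the aryl bromide and the methyl ether untouched.

Step 2
Reactants: 2 (2-bromo-3-methoxyphenyl)methanol
Product: 3 (2-bromo-3-methoxyphenyl)methyl N,N-di(propan-2-yl)carbamate
Conditions: NaH, THF, 0 °C; then iPr2NC(O)Cl, 60 °C
Reagents that add atoms: N,N-di(propan-2-yl)carbamoyl chloride, CC(C)N(C(C)C)C(Cl)=O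
Why: O-Carbamoylation of the sodium alkoxide (nucleophilic acyl substitution) installs the group that later directs the benzylic lithiation and leaves from C1.

Step 3
Reactants: 4 8-methoxynaphthalen-1-ol
Product: 5 4-bromo-8-methoxynaphthalen-1-ol
Conditions: NBS (1.0 equiv), MeCN, −30 → 0 °C
Reagents that add atoms: N-bromosuccinimide, BrN1C(=O)CCC1=O
Why: Electrophilic aromatic bromination should go para to the free hydroxyl group, the strongest donor of the naphthalene and further activated by its hydrogen bond to the peri methoxy oxygen, while low temperature and one equivalent of reagent hold back ortho- and dibromination.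

Step 4
Reactants: 5 4-bromo-8-methoxynaphthalen-1-ol
Product: 6 [(4-bromo-8-methoxynaphthalen-1-yl)oxy]tri(propan-2-yl)silane
Conditions: TIPSOTf, 2,6-lutidine, CH2Cl2, 0 → 25 °C
Reagents that add atoms: tri(propan-2-yl)silyl trifluoromethanesulfonate, CC(C)[Si](OS(=O)(=O)C(F)(F)F)(C(C)C)C(C)C
Why: Silylation of the hindered phenol with the silyl triflate gives an aryl silyl ether that should withstand the Grignard, lithium amide and mild oxidation steps ahead and is cleaved by fluoride at the end.

Step 5
Reactants: 6 [(4-bromo-8-methoxynaphthalen-1-yl)oxy]tri(propan-2-yl)silane; 7 methyl acrylate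
Product: 8 methyl (2E)-3-ArN-prop-2-enoate
Conditions: Pd(OAc)2 (5 mol%), P(o-tol)3 (10 mol%), Et3N, DMF, 100 °C
Reagents that add atoms: none
Why: Mizoroki–Heck reaction of the aryl bromide with the acrylate gives the E-arylacrylate, the geometry following from syn-insertion and syn-β-hydride elimination.

Step 6
Reactants: 8 methyl (2E)-3-ArN-prop-2-enoate
Product: 9 (2E)-3-ArN-prop-2-en-1-ol
Conditions: DIBAL-H (2.5 equiv), CH2Cl2, −78 °C; aq. potassium sodium tartrate
Reagents that add atoms: none
Why: 1,2-Reduction of the conjugated ester with DIBAL-H gives the allylic alcohol and keeps the E double bond and the aryl silyl ether.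

Step 7
Reactants: 9 (2E)-3-ArN-prop-2-en-1-ol
Product: 10 diethyl (2E)-3-ArN-prop-2-en-1-yl phosphate
Conditions: ClP(O)(OEt)2, Et3N, DMAP (cat.), CH2Cl2, 0 °C
Reagents that add atoms: diethyl chlorophosphate, CCOP(=O)(Cl)OCC
Why: Phosphorylation of the primary allylic alcohol provides the leaving group suited to copper-catalysed SN2′ substitution; the electron-rich phosphate is to be used without chromatography.

Step 8
Reactants: 3 (2-bromo-3-methoxyphenyl)methyl N,N-di(propan-2-yl)carbamate; 10 diethyl (2E)-3-ArN-prop-2-en-1-yl phosphate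
Product: 12 {3-methoxy-2-[(1S)-1-ArN-prop-2-en-1-yl]phenyl}methyl N,N-di(propan-2-yl)carbamate, via arylmagnesium bromide 11 (not isolated)
Conditions: 3, Mg, THF, 50 °C; then 10, CuTC (5 mol%), chiral 4,5-diphenylimidazolinium chloride (NHC precursor, 6 mol%), CH2Cl2, −78 °C
Reagents that add atoms: none
Why: Copper-catalysed enantioselective allylic arylation (SN2′): the arylcopper species from Grignard reagent 11 attacks the naphthyl-bearing γ-carbon anti to the phosphate and reductive elimination gives the branched alkene, the chiral N-heterocyclic carbene ligand (antipode chosen for S) deciding the alkene face and so setting C4.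

Step 9
Reactants: 12 {3-methoxy-2-[(1S)-1-ArN-prop-2-en-1-yl]phenyl}methyl N,N-di(propan-2-yl)carbamate; 13 pinacolborane (4,4,5,5-tetramethyl-1,3,2-dioxaborolane)
Product: 14 {3-methoxy-2-[(1S)-1-ArN-3-(4,4,5,5-tetramethyl-1,3,2-dioxaborolan-2-yl)propyl]phenyl}methyl N,N-di(propan-2-yl)carbamate
Conditions: [Ir(cod)Cl]2 (1.5 mol%), dppe (3 mol%), CH2Cl2, 25 °C
Reagents that add atoms: none
Why: Iridium-catalysed hydroboration of the monosubstituted alkene with pinacolborane places boron on the terminal carbon (anti-Markovnikov) and gives the pinacol boronate directly without touching C4.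

Step 10
Reactants: 14 {3-methoxy-2-[(1S)-1-ArN-3-(4,4,5,5-tetramethyl-1,3,2-dioxaborolan-2-yl)propyl]phenyl}methyl N,N-di(propan-2-yl)carbamate
Product: 17 2-[(1R,4S)-4-ArN-5-methoxy-1,2,3,4-tetrahydronaphthalen-1-yl]-4,4,5,5-tetramethyl-1,3,2-dioxaborolane (1,4-trans), via lithiated carbamate 15 (not isolated), via cyclic boronate complex 16 (not isolated)
Conditions: LDA (1.3 equiv, slow addition), THF (0.02 M), −78 °C, 2 h; then → 40 °C
Reagents that add atoms: none
Why: Proposed new method: LDA removes a proton from the benzylic CH2 next to the carbamate (dipole-stabilised, configurationally labile α-oxy carbanion 15) in the presence of the boronate, which it does not consume; the carbanion adds to the tethered boron to give the seven-membered boronate complex 16, and on warming the ring bond B–C2, antiperiplanar to C1–O, shifts to C1 with loss of the carbamate and inversion at C1. The closest known reaction type is the lithiation–borylation homologation of benzylic carbamates with alkyl pinacol boronates under in situ deprotonation by a lithium amide; new here is that the migrating carbon belongs to the boracycle, so that the 1,2-metallate shift contracts the ring. The six-membered carbocycle is therefore closed by ring contraction of a seven-membered ate complex (C1–C2 formed by 1,2-shift), not by direct 6-exo-tet alkylation. The new stereocentre C1 is controlled by C4: in a chair-like complex the naphthyl group is pseudoaxial (it avoids the peri C5–OMe), boron is bound on the face of C3, and the carbamate must be pseudoequatorial to lie anti to B–C2, so boron should end on the face opposite the naphthyl group (1,4-trans, 1R,4S). The step needs site-selective deprotonation at C1 rather than at the doubly benzylic C4–H, which the coordinating carbamate and the crowding at C4 secure, and migration of C2 rather than of a pinacol oxygen, which the antiperiplanar ring bond secures; high dilution favours intramolecular capture. The C1 configuration is not needed later, since steps 12 and 13 reset it.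

Step 11
Reactants: 17 2-[(1R,4S)-4-ArN-5-methoxy-1,2,3,4-tetrahydronaphthalen-1-yl]-4,4,5,5-tetramethyl-1,3,2-dioxaborolane
Product: 18 (1R,4S)-4-ArN-5-methoxy-1,2,3,4-tetrahydronaphthalen-1-ol (1,4-trans)
Conditions: NaBO3·4H2O, THF/H2O (1:1), 25 °C
Reagents that add atoms: sodium perborate, [Na+].[Na+].O[B-]1(O)OO[B-](O)(O)OO1
Why: Oxidation of the C–B bond by perborate (boron-to-oxygen 1,2-shift of C1) is stereoretentive and mild enough to spare the aryl silyl ether.

Step 12
Reactants: 18 (1R,4S)-4-ArN-5-methoxy-1,2,3,4-tetrahydronaphthalen-1-ol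
Product: 19 (4S)-4-ArN-5-methoxy-3,4-dihydronaphthalen-1(2H)-one
Conditions: DMP, CH2Cl2, 0 → 25 °C
Reagents that add atoms: none
Why: Dess–Martin oxidation of the secondary benzylic alcohol gives the tetralone under near-neutral conditions; C1 is flattened on purpose so that either C1 epimer of the boronate leads to the same ketone, while the non-enolisable C4 centre stays as it is.

Step 13
Reactants: 19 (4S)-4-ArN-5-methoxy-3,4-dihydronaphthalen-1(2H)-one
Product: 20 (1S,4S)-4-ArN-5-methoxy-1,2,3,4-tetrahydronaphthalen-1-ol (1,4-cis)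
Conditions: (R)-Me-CBS (20 mol%), BH3·SMe2, THF, −20 °C; MeOH
Reagents that add atoms: none
Why: Corey–Bakshi–Shibata reduction with the (R)-oxazaborolidine should deliver hydride to the carbonyl face that gives the (1S)-alcohol, which is also the face opposite the pseudoaxial C4 naphthyl group, so that reagent and substrate control act together and set C1 cis to C4.

Step 14
Reactants: 20 (1S,4S)-4-ArN-5-methoxy-1,2,3,4-tetrahydronaphthalen-1-ol
Product: 21 (1S,4S)-4-(4-hydroxy-5-methoxynaphthalen-1-yl)-5-methoxy-1,2,3,4-tetrahydronaphthalen-1-ol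
Conditions: TBAF, AcOH, THF, 0 °C
Reagents that add atoms: none
Why: Fluoride-induced cleavage of the Si–O bond (desilylation), buffered with acetic acid, frees the naphthol and leaves the benzylic alcohol, both methyl ethers and both stereocentres untouched.

Compound list
1 | 2-bromo-3-methoxybenzaldehyde | COc1cccc(C=O)c1Br | starting material
2 | (2-bromo-3-methoxyphenyl)methanol | COc1cccc(CO)c1Br | intermediate
3 | (2-bromo-3-methoxyphenyl)methyl N,N-di(propan-2-yl)carbamate | COc1cccc(COC(=O)N(C(C)C)C(C)C)c1Br | intermediate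
4 | 8-methoxynaphthalen-1-ol | COc1cccc2cccc(O)c12 | starting material
5 | 4-bromo-8-methoxynaphthalen-1-ol | COc1cccc2c(Br)ccc(O)c12 | intermediate
6 | [(4-bromo-8-methoxynaphthalen-1-yl)oxy]tri(propan-2-yl)silane | COc1cccc2c(Br)ccc(O[Si](C(C)C)(C(C)C)C(C)C)c12 | intermediate
7 | methyl acrylate | C=CC(=O)OC | starting material
8 | methyl (2E)-3-(5-methoxy-4-{[tri(propan-2-yl)silyl]oxy}naphthalen-1-yl)prop-2-enoate | COC(=O)/C=C/c1ccc(O[Si](C(C)C)(C(C)C)C(C)C)c2c(OC)cccc12 | intermediate
9 | (2E)-3-(5-methoxy-4-{[tri(propan-2-yl)silyl]oxy}naphthalen-1-yl)prop-2-en-1-ol | OC/C=C/c1ccc(O[Si](C(C)C)(C(C)C)C(C)C)c2c(OC)cccc12 | intermediate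
10 | diethyl (2E)-3-(5-methoxy-4-{[tri(propan-2-yl)silyl]oxy}naphthalen-1-yl)prop-2-en-1-yl phosphate | CCOP(=O)(OCC)OC/C=C/c1ccc(O[Si](C(C)C)(C(C)C)C(C)C)c2c(OC)cccc12 | intermediate
11 | [2-({[di(propan-2-yl)carbamoyl]oxy}methyl)-6-methoxyphenyl]magnesium bromide | COc1cccc(COC(=O)N(C(C)C)C(C)C)c1[Mg]Br | intermediate (not isolated)
12 | {3-methoxy-2-[(1S)-1-ArN-prop-2-en-1-yl]phenyl}methyl N,N-di(propan-2-yl)carbamate | COc1cccc(COC(=O)N(C(C)C)C(C)C)c1[C@H](c1ccc(O[Si](C(C)C)(C(C)C)C(C)C)c2c(OC)cccc12)C=C | intermediate
13 | pinacolborane (4,4,5,5-tetramethyl-1,3,2-dioxaborolane) | B1OC(C)(C)C(C)(C)O1 | starting material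
14 | {3-methoxy-2-[(1S)-1-ArN-3-(4,4,5,5-tetramethyl-1,3,2-dioxaborolan-2-yl)propyl]phenyl}methyl N,N-di(propan-2-yl)carbamate | COc1cccc(COC(=O)N(C(C)C)C(C)C)c1[C@H](c1ccc(O[Si](C(C)C)(C(C)C)C(C)C)c2c(OC)cccc12)CCB1OC(C)(C)C(C)(C)O1 | intermediate (key-step precursor)
15 | 14 lithiated at the carbamate-bearing benzylic carbon C1 (configuration at C1 labile) | COc1cccc(C([Li])OC(=O)N(C(C)C)C(C)C)c1[C@H](c1ccc(O[Si](C(C)C)(C(C)C)C(C)C)c2c(OC)cccc12)CCB1OC(C)(C)C(C)(C)O1 | intermediate (not isolated)
16 | lithium boronate complex with boron in a seven-membered ring (B–C1–C8a–C4a–C4–C3–C2) and held by pinacol; C1 bears H and OCb, OCb trans to ArN | [Li+].COc1cccc2c1[C@H](c1ccc(O[Si](C(C)C)(C(C)C)C(C)C)c3c(OC)cccc13)CC[B-]1(OC(C)(C)C(C)(C)O1)[C@H]2OC(=O)N(C(C)C)C(C)C | intermediate (not isolated)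
17 | 2-[(1R,4S)-4-ArN-5-methoxy-1,2,3,4-tetrahydronaphthalen-1-yl]-4,4,5,5-tetramethyl-1,3,2-dioxaborolane (1,4-trans) | COc1cccc2c1[C@H](c1ccc(O[Si](C(C)C)(C(C)C)C(C)C)c3c(OC)cccc13)CC[C@H]2B1OC(C)(C)C(C)(C)O1 | intermediate (key-step product)
18 | (1R,4S)-4-ArN-5-methoxy-1,2,3,4-tetrahydronaphthalen-1-ol (1,4-trans) | COc1cccc2c1[C@H](c1ccc(O[Si](C(C)C)(C(C)C)C(C)C)c3c(OC)cccc13)CC[C@H]2O | intermediate
19 | (4S)-4-ArN-5-methoxy-3,4-dihydronaphthalen-1(2H)-one | COc1cccc2c1[C@H](c1ccc(O[Si](C(C)C)(C(C)C)C(C)C)c3c(OC)cccc13)CCC2=O | intermediate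
20 | (1S,4S)-4-ArN-5-methoxy-1,2,3,4-tetrahydronaphthalen-1-ol (1,4-cis) | COc1cccc2c1[C@H](c1ccc(O[Si](C(C)C)(C(C)C)C(C)C)c3c(OC)cccc13)CC[C@@H]2O | intermediate
21 | (1S,4S)-4-(4-hydroxy-5-methoxynaphthalen-1-yl)-5-methoxy-1,2,3,4-tetrahydronaphthalen-1-ol | COc1cccc2c1[C@H](c1ccc(O)c3c(OC)cccc13)CC[C@@H]2O | target

Total step count: 14. Longest linear sequence: 12 steps (steps 3–14, from 8-methoxynaphthalen-1-ol 4).

Steps most likely to fail

1. Step 10 (Proposed new method). The C1 carbanion may be captured between molecules instead of by its own boronate, may undergo 1,2-carbamoyl shift before capture, or the seven-membered complex may revert instead of contracting. The fallback uses known chemistry and forms the same C1–C2 bond by alkylation of the lithiated carbamate. It sets out from 14, whose C–B bond is oxidised (NaBO3·4H2O, THF/H2O) to the primary alcohol F1. Chlorination (PPh3, N-chlorosuccinimide, THF, 0 °C) should give the primary chloride F2. Carbamate-directed benzylic lithiation (s-BuLi, TMEDA, Et2O, −78 °C, then warming) should be followed by intramolecular 6-exo-tet displacement of chloride, giving the tetralin-1-yl carbamate F3 as its C1 epimers. Reductive cleavage of the carbamate (LiAlH4, THF) should free the alcohols 18 and 20, and Dess–Martin oxidation of the mixture as in step 12 returns the material to the route at 19.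

2. Step 8. Transfer of the doubly ortho-substituted aryl group from copper may be slow, so that uncatalysed attack at the phosphate-bearing carbon (linear product) or poor facial selectivity takes over; the electron-rich allylic phosphate may also ionise. The fallback replaces allylic substitution by rhodium-catalysed asymmetric conjugate addition (Hayashi–Miyaura reaction) and sets out from 3 and 8. Grignard reagent 11, made from 3, is quenched with B(OMe)3 and hydrolysed to the arylboronic acid F4. Its addition to enoate 8 ([RhCl(C2H4)2]2, chiral diene ligand of the antipode giving S, aq. KOH, dioxane, 50 °C) should give the (3S)-3,3-diarylpropanoate F5, with C4 set by the ligand. LiBH4 reduction should give the alcohol F1 described above, iodination (I2, PPh3, imidazole) the primary iodide F6, and copper-catalysed borylation (CuI, PPh3, LiOtBu, B2pin2, DMF) returns to the route at 14, so that step 9 is not needed.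

3. Step 9. An iridium hydride may move the terminal double bond into conjugation with the two aryl groups, which would erase C4, or addition next to the crowded diarylmethine may be slow. The fallback brings in boron together with its carbon by cross-metathesis instead of hydroboration and sets out from 12. Reaction of 12 with vinylboronic acid pinacol ester (second-generation phosphine-free ruthenium alkylidene catalyst, 1,4-benzoquinone, CH2Cl2, 40 °C) should give the E-alkenylboronate F7. Diimide reduction of its C=C bond (2-nitrobenzenesulfonohydrazide, Et3N, CH2Cl2) returns to the route at 14.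

Further compounds
F1 | step 10 | {2-[(1S)-1-ArN-3-hydroxypropyl]-3-methoxyphenyl}methyl N,N-di(propan-2-yl)carbamate | COc1cccc(COC(=O)N(C(C)C)C(C)C)c1[C@H](c1ccc(O[Si](C(C)C)(C(C)C)C(C)C)c2c(OC)cccc12)CCO
F2 | step 10 | {2-[(1S)-1-ArN-3-chloropropyl]-3-methoxyphenyl}methyl N,N-di(propan-2-yl)carbamate | COc1cccc(COC(=O)N(C(C)C)C(C)C)c1[C@H](c1ccc(O[Si](C(C)C)(C(C)C)C(C)C)c2c(OC)cccc12)CCCl
F3 | step 10 | (4S)-4-ArN-5-methoxy-1,2,3,4-tetrahydronaphthalen-1-yl N,N-di(propan-2-yl)carbamate (C1 epimers) | COc1cccc2c1[C@H](c1ccc(O[Si](C(C)C)(C(C)C)C(C)C)c3c(OC)cccc13)CCC2OC(=O)N(C(C)C)C(C)C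
F4 | step 8 | [2-({[di(propan-2-yl)carbamoyl]oxy}methyl)-6-methoxyphenyl]boronic acid | COc1cccc(COC(=O)N(C(C)C)C(C)C)c1B(O)O
F5 | step 8 | methyl (3S)-3-ArN-3-[2-({[di(propan-2-yl)carbamoyl]oxy}methyl)-6-methoxyphenyl]propanoate | COc1cccc(COC(=O)N(C(C)C)C(C)C)c1[C@H](c1ccc(O[Si](C(C)C)(C(C)C)C(C)C)c2c(OC)cccc12)CC(=O)OC
F6 | step 8 | {2-[(1S)-1-ArN-3-iodopropyl]-3-methoxyphenyl}methyl N,N-di(propan-2-yl)carbamate | COc1cccc(COC(=O)N(C(C)C)C(C)C)c1[C@H](c1ccc(O[Si](C(C)C)(C(C)C)C(C)C)c2c(OC)cccc12)CCI
F7 | step 9 | {3-methoxy-2-[(1S,2E)-1-ArN-3-(4,4,5,5-tetramethyl-1,3,2-dioxaborolan-2-yl)prop-2-en-1-yl]phenyl}methyl N,N-di(propan-2-yl)carbamate | COc1cccc(COC(=O)N(C(C)C)C(C)C)c1[C@H](c1ccc(O[Si](C(C)C)(C(C)C)C(C)C)c2c(OC)cccc12)/C=C/B1OC(C)(C)C(C)(C)O1
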